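Decide first whether to leave the flask running to 2.0 min or to stop it early, at the top of D. The flask and the elm run are one charge, so the elm readings speak for it directly.

| flask | E | remark | time |
|---|---|---|---|
| elm | 1.5 M | the very flask that is asked about, followed so far |  |
| ash | 2.2 M | run made earlier |  |
| flask | 1.5 M |  | 2.0 min |

| run | time / s | D / % | E / % |
|---|---|---|---|
| elm | 12.0 | 28 | 68 |
| elm | 25.0 | 40 | 53 |
| elm | 40.0 | 45 | 35 |
| elm | 50.0 | 49 | 32 |
| elm | 60.0 | 48 | 29 |
| ash | 10.0 | 32 | 65 |
| ash | 15.0 | 40 | 54 |
| ash | 25.0 | 46 | 41 |
| ash | 50.0 | 53 | 23 |

(scatter of a reading: 1.5 percentage points)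

- percent here means E units held: one D counts as two

- amount of D in percent of the E charged, at 6.0 s, 30 s and 2.0 min

Work in fractions of the charge: e for E, d for D, and m for what is missing from the two. Suppose D is made from two E and lost by meeting E. Then making goes as e² and loss as e·d, so D rises while d/e stays below a constant and falls above it. Call this constant the turning ratio T, a selectivity factor. Each meeting moves 3 units of the charge into m, which is small at first, so treat it as a correction and put d ≈ 1 − e inside it:

m ≈ (3/2T) · (ln(1/e) − 1 + e)

Put in the elm reading at 40.0 s, with e = 35% and d = 45%:

T = 3.00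

This is a reading, with the scatter of both percentages in it.

Next extend the straight line of 1/e through the elm reading at 60.0 s out to 2.0 min:

e ≈ 17.0%

The forecast gives 19%, 44% and 35%, and of its two routes it says: “An E + D route fits only slightly worse, though, and it would leave more D at long times.” I take the E + D route, and the two of us part at 2.0 min. The forecast's last value has D past its top, yet over my e it gives d/e = 2.06, less than T, which by my rule is a D still rising. My own estimate of D for that time is T·e = 51.0%, which puts d/e at T, so I expect D to stand about at its top by then. So leave the flask running.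

The flask gives 17.1%, 44.1% and 53.2%.

    2 E → D (k = 0.0120 M⁻¹ s⁻¹)
    E + D → G (k = 0.00830 M⁻¹ s⁻¹)
    E → X (k = 9.60 × 10⁻⁶ s⁻¹)

At 0.279 min the flask makes D 5.19 times as fast as it uses it up, and at 2.00 min that ratio is 0.815, with d/e at 3.55, above T = 3.00. The ash run at 50.0 s read d/e = 2.30, below T, and its D had gone from 46% at 25.0 s up to 53%.

(Readings and results were computed for substances that don't exist; the scatter is artificial.)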